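The target is a 4→8-linked dimer of two 2,3-cis flavan-3-ols. Both pyran rings are cut at their aryl–C4 bonds, C4–C4a (ring C) and C4'–C4a' (ring F). The key step exploits that C4 lies between two phloroglucinol carbons, C4a of ring A and C8' of ring D, and that C4' ends on C4a' of ring D: one acid treatment ionises the C4 carbinol, which ring A traps, and opens the C3'–C4' epoxide at C4', closing both rings and setting C4. Its precursor is an open-chain bis(aryl ether) with C2, C3, C2' and C3' in place, a C3 benzyl ether, an epimeric C4 carbinol and a terminal epoxide; both chains derive from one (R)-glycerate ester.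

Key step: step 16

Remarks on the chemistry (assumptions):
- Flavan numbering is used throughout, also for the open-chain compounds. Unprimed locants and rings A (trioxygenated arene), B (phenyl) and C (pyran) belong to the upper unit; primed locants and rings D, E and F belong to the lower unit.
- The target SMILES is read as (2R,3R,4R) in the upper unit and (2R,3R) in the lower unit: both units 2,3-cis, upper unit 3,4-trans.
- Ester 1 is taken as the commercial (R) enantiomer and 3 as a commercial solution.
- The C4 carbinol is carried as the mixture of both epimers from its formation to the key step and is never oxidised to a ketone; after it exists, only basic or neutral conditions are used.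

Step 1
Reactants: 1 methyl (R)-2,2-dimethyl-1,3-dioxolane-4-carboxylate
Product: 2 (R)-N-methoxy-N,2,2-trimethyl-1,3-dioxolane-4-carboxamide
Conditions: MeNH(OMe)·HCl, iPrMgCl, THF, −20 °C
Reagents that add atoms: N,O-dimethylhydroxylamine hydrochloride, CNOC.Cl
Why: Magnesium-amide aminolysis of the ester (Weinreb amide formation) should run at low temperature without enolising the α-alkoxy centre, so the (R) configuration is kept.

Step 2
Reactants: 2 (R)-N-methoxy-N,2,2-trimethyl-1,3-dioxolane-4-carboxamide; 3 phenylmagnesium bromide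
Product: 4 (R)-(2,2-dimethyl-1,3-dioxolan-4-yl)(phenyl)methanone
Conditions: PhMgBr, THF, 0 °C; aq NH4Cl
Reagents that add atoms: none
Why: Weinreb ketone synthesis, in which the chelated tetrahedral magnesium adduct survives until the quench, so one phenyl group is delivered and the stereocentre is untouched.

Step 3
Reactants: 4 (R)-(2,2-dimethyl-1,3-dioxolan-4-yl)(phenyl)methanone
Product: 5 (S)-[(R)-2,2-dimethyl-1,3-dioxolan-4-yl](phenyl)methanol (anti alcohol)
Conditions: Zn(BH4)2, Et2O, −30 → 0 °C
Reagents that add atoms: none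
Why: Chelation-controlled (Cram-chelate) ketone reduction, in which zinc bridges the carbonyl oxygen and the α-oxygen of the dioxolane and hydride enters from the face that carries the α-hydrogen, which should set the (S)-carbinol anti to the (R) centre.

Step 4
Reactants: 5 (S)-[(R)-2,2-dimethyl-1,3-dioxolan-4-yl](phenyl)methanol; 6 3,5-bis(benzyloxy)phenol
Product: 7 (R)-4-[(R)-[3,5-bis(benzyloxy)phenoxy](phenyl)methyl]-2,2-dimethyl-1,3-dioxolane (threo aryl ether)
Conditions: PPh3, DIAD, toluene, 0 °C → rt
Reagents that add atoms: none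
Why: Mitsunobu etherification of a secondary benzylic alcohol with a phenol proceeds by SN2 attack of the phenoxide on the alkoxyphosphonium ion, so the carbinol is inverted to the (R)-aryl ether, which is C2 with O1 and ring A in place.

Step 5
Reactants: 7 (R)-4-[(R)-[3,5-bis(benzyloxy)phenoxy](phenyl)methyl]-2,2-dimethyl-1,3-dioxolane
Product: 8 (2R,3R)-3-[3,5-bis(benzyloxy)phenoxy]-3-phenylpropane-1,2-diol
Conditions: AcOH/H2O/THF (4:1:1), 45 °C
Reagents that add atoms: none
Why: Acid-catalysed acetal hydrolysis in an aqueous medium, where water outcompetes the electron-rich ring A for the transient oxocarbenium ion, frees the diol without touching C2 or C3.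

Step 6
Reactants: 8 (2R,3R)-3-[3,5-bis(benzyloxy)phenoxy]-3-phenylpropane-1,2-diol
Product: 9 (1R,2R)-1-[3,5-bis(benzyloxy)phenoxy]-1-phenyl-3-(trityloxy)propan-2-ol
Conditions: TrCl, Et3N, DMAP (cat.), CH2Cl2, rt
Reagents that add atoms: trityl chloride, ClC(c1ccccc1)(c1ccccc1)c1ccccc1
Why: Tritylation is selective for the primary hydroxyl on steric grounds, so the C3 hydroxyl stays free for the next step.

Step 7
Reactants: 9 (1R,2R)-1-[3,5-bis(benzyloxy)phenoxy]-1-phenyl-3-(trityloxy)propan-2-ol
Product: 10 (2R,3R)-2-(benzyloxy)-3-[3,5-bis(benzyloxy)phenoxy]-3-phenylpropyl trityl ether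
Conditions: NaH, BnBr, Bu4NI (cat.), DMF, 0 °C → rt
Reagents that add atoms: benzyl bromide, BrCc1ccccc1
Why: Williamson etherification of the secondary alkoxide installs the C3 benzyl ether, and a trityl ether cannot migrate under base, so the regiochemistry is unambiguous.

Step 8
Reactants: 10 (2R,3R)-2-(benzyloxy)-3-[3,5-bis(benzyloxy)phenoxy]-3-phenylpropyl trityl ether
Product: 11 (2R,3R)-2-(benzyloxy)-3-[3,5-bis(benzyloxy)phenoxy]-3-phenylpropan-1-ol
Conditions: TsOH·H2O (cat.), MeOH/CH2Cl2 (1:1), rt
Reagents that add atoms: none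
Why: Acid-catalysed SN1 methanolysis cleaves only the trityl ether, the trityl cation being trapped by the solvent, while the benzyl ethers and the benzylic aryl ether stay intact.

Step 9
Reactants: 11 (2R,3R)-2-(benzyloxy)-3-[3,5-bis(benzyloxy)phenoxy]-3-phenylpropan-1-ol
Product: 12 (2S,3R)-2-(benzyloxy)-3-[3,5-bis(benzyloxy)phenoxy]-3-phenylpropanal
Conditions: Dess–Martin periodinane, CH2Cl2, 0 °C → rt
Reagents that add atoms: none
Why: Dess–Martin oxidation is near-neutral and stops at the aldehyde, so the α-benzyloxy centre (C3) should not epimerise and the β-aryloxy group should not be eliminated, provided 12 is used at once without chromatography.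

Step 10
Reactants: 6 3,5-bis(benzyloxy)phenol
Product: 13 3,5-bis(benzyloxy)-2-bromophenol
Conditions: NBS, iPr2NH (cat.), CH2Cl2, −78 → 0 °C
Reagents that add atoms: N-bromosuccinimide, O=C1CCC(=O)N1Br
Why: Electrophilic aromatic bromination under amine catalysis should deliver bromine ortho to the free hydroxyl through the hydrogen-bonded N-bromoamine, at one of two equivalent positions, with one equivalent at low temperature limiting dibromination and the symmetric para isomer removable by chromatography.

Step 11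
Reactants: 5 (S)-[(R)-2,2-dimethyl-1,3-dioxolan-4-yl](phenyl)methanol; 13 3,5-bis(benzyloxy)-2-bromophenol
Product: 14 (R)-4-[(R)-[3,5-bis(benzyloxy)-2-bromophenoxy](phenyl)methyl]-2,2-dimethyl-1,3-dioxolane
Conditions: PPh3, DIAD, toluene, 0 °C → rt
Reagents that add atoms: none
Why: Mitsunobu etherification as in step 4, helped by the higher acidity of the ortho-bromophenol, gives by SN2 inversion the (R)-aryl ether that becomes C2' with O1' and places bromine on the future C8'.

Step 12
Reactants: 14 (R)-4-[(R)-[3,5-bis(benzyloxy)-2-bromophenoxy](phenyl)methyl]-2,2-dimethyl-1,3-dioxolane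
Product: 15 (2R,3R)-3-[3,5-bis(benzyloxy)-2-bromophenoxy]-3-phenylpropane-1,2-diol
Conditions: AcOH/H2O/THF (4:1:1), 45 °C
Reagents that add atoms: none
Why: Aqueous acid-catalysed acetal hydrolysis as in step 5 frees the diol that will later become the epoxide, and the aryl bromide is inert.

Step 13
Reactants: 15 (2R,3R)-3-[3,5-bis(benzyloxy)-2-bromophenoxy]-3-phenylpropane-1,2-diol
Product: 16 (2R,3R)-3-[3,5-bis(benzyloxy)-2-bromophenoxy]-3-phenylpropane-1,2-diol bis(tert-butyldimethylsilyl) ether
Conditions: TBSOTf, 2,6-lutidine, CH2Cl2, 0 °C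
Reagents that add atoms: tert-butyldimethylsilyl triflate, CC(C)(C)[Si](C)(C)OS(=O)(=O)C(F)(F)F
Why: Silylation with a silyl triflate and a hindered pyridine base covers both hydroxyls with groups that are inert to organolithiums and are later removed by fluoride, so no acid is needed once the C4 carbinol exists.

Step 14
Reactants: 16 (2R,3R)-3-[3,5-bis(benzyloxy)-2-bromophenoxy]-3-phenylpropane-1,2-diol bis(tert-butyldimethylsilyl) ether; 12 (2S,3R)-2-(benzyloxy)-3-[3,5-bis(benzyloxy)phenoxy]-3-phenylpropanal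
Product: 19 open-chain triol (C4 carbinol as both epimers; free C3'–C4' diol), via aryllithium 17 (not isolated), via bis-silyl carbinol 18 (not isolated)
Conditions: n-BuLi, THF, −78 °C; 12, −78 °C; then Bu4NF, 0 °C → rt
Reagents that add atoms: n-butyllithium, [Li]CCCC (its lithium is held by 17 only)
Why: Bromine–lithium exchange places lithium on the future C8', ortho to O1', and 1,2-addition to the aldehyde forms the C4–C8' bond (the C4 configuration is irrelevant because both epimers give one cation), after which fluoride cleaves both silyl ethers in the same flask under non-acidic conditions that the 2,4,6-trialkoxybenzylic carbinol tolerates.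

Step 15
Reactants: 19 open-chain triol (C4 carbinol as both epimers; free C3'–C4' diol)
Product: 21 open-chain bis(aryl ether) with C4 carbinol (both epimers), C3 benzyl ether and (R)-configured C3'–C4' epoxide, via primary tosylate 20 (not isolated)
Conditions: TsCl, Et3N, Bu2SnO (cat.), CH2Cl2, 0 °C → rt; then K2CO3, MeOH, rt
Reagents that add atoms: p-toluenesulfonyl chloride, Cc1ccc(cc1)S(Cl)(=O)=O (the tosyl group is held by 20 only)
Why: Tin-catalysed sulfonylation through the stannylene acetal of the 1,2-diol is selective for the primary hydroxyl, and the C3' alkoxide then displaces the tosylate (3-exo-tet Williamson closure), so C3' keeps its configuration and only base meets the acid-labile C4 carbinol.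

Step 16
Reactants: 21 open-chain bis(aryl ether) with C4 carbinol (both epimers), C3 benzyl ether and (R)-configured C3'–C4' epoxide
Product: 23 (2R,3R,4R)-3,5,7-tris(benzyloxy)-4-[(2R,3R)-5,7-bis(benzyloxy)-3-hydroxy-2-phenylchroman-8-yl]-2-phenylchromane (pentabenzyl ether of the target with free 3'-OH), via ring-C-closed epoxide 22 (not isolated)
Conditions: Sc(OTf)3 (cat.), HFIP/CH2Cl2 (1:1), 0.005 M, 0 °C → rt
Reagents that add atoms: none
Why: In the strongly ionising but weakly nucleophilic and weakly basic hexafluoroisopropanol medium, Sc(OTf)3 should convert either C4 epimer into one 2,4,6-trialkoxybenzyl cation stabilised by ring D, which a carbon of ring A ortho to O1 captures to give 22, after which the same acid activates the epoxide for attack by C4a' of ring D. The closest known reaction types are the dehydrative intramolecular Friedel–Crafts alkylation of electron-rich benzylic alcohols and the Lewis-acid epoxy–arene cyclisation of aryl glycidyl ethers to chroman-3-ols. Ring C closes as a six-membered Friedel–Crafts cycloalkylation (exo to the departing C4–O bond) at one of the two identical ortho positions of ring A, and ring F closes 6-endo at the unsubstituted epoxide carbon C4', so the C3'–O bond and the C3' configuration are not touched. C4 is the only new stereocentre: in a chair-like closure with the C2 phenyl equatorial and the C3 benzyloxy group axial, ring D should take the pseudo-axial place on the face opposite the C3–O bond, away from the developing peri contact with the C5 benzyloxy group, which leads to the 3,4-trans (4R) isomer. The step needs 3,4-trans over 3,4-cis closure, which rests on that C3/C5 bias, and 6-endo over 5-exo epoxide opening, which rests on the primary epoxide terminus and on C4a' being the single free position next to O1'. High dilution should suppress intermolecular arylation, and the etherified C3 oxygen keeps a pinacol-type shift from ending in a ketone.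

Step 17
Reactants: 23 (2R,3R,4R)-3,5,7-tris(benzyloxy)-4-[(2R,3R)-5,7-bis(benzyloxy)-3-hydroxy-2-phenylchroman-8-yl]-2-phenylchromane
Product: 24 (2R,3R,4R)-4-[(2R,3R)-3,5,7-trihydroxy-2-phenylchroman-8-yl]-2-phenylchromane-3,5,7-triol (target)
Conditions: H2 (1 atm), Pd(OH)2/C, THF/MeOH (1:1), rt
Reagents that add atoms: none
Why: Catalytic hydrogenolysis cleaves the four aryl benzyl ethers and the C3 alkyl benzyl ether, while the C2–O1 and C2'–O1' ring bonds of flavans and the C4–C8' bond resist these conditions and no stereocentre is involved.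

Compound list
1 | methyl (R)-2,2-dimethyl-1,3-dioxolane-4-carboxylate | COC(=O)[C@H]1COC(C)(C)O1 | starting material
2 | (R)-N-methoxy-N,2,2-trimethyl-1,3-dioxolane-4-carboxamide | CON(C)C(=O)[C@H]1COC(C)(C)O1 | intermediate
3 | phenylmagnesium bromide | Br[Mg]c1ccccc1 | starting material
4 | (R)-(2,2-dimethyl-1,3-dioxolan-4-yl)(phenyl)methanone | O=C(c1ccccc1)[C@H]1COC(C)(C)O1 | intermediate
5 | (S)-[(R)-2,2-dimethyl-1,3-dioxolan-4-yl](phenyl)methanol (anti) | O[C@@H](c1ccccc1)[C@H]1COC(C)(C)O1 | intermediate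
6 | 3,5-bis(benzyloxy)phenol | Oc1cc(OCc2ccccc2)cc(OCc2ccccc2)c1 | starting material
7 | (R)-4-[(R)-[3,5-bis(benzyloxy)phenoxy](phenyl)methyl]-2,2-dimethyl-1,3-dioxolane | c1ccccc1COc1cc(OCc2ccccc2)cc(c1)O[C@H](c1ccccc1)[C@H]1COC(C)(C)O1 | intermediate
8 | (2R,3R)-3-[3,5-bis(benzyloxy)phenoxy]-3-phenylpropane-1,2-diol | c1ccccc1COc1cc(OCc2ccccc2)cc(c1)O[C@H](c1ccccc1)[C@H](O)CO | intermediate
9 | (1R,2R)-1-[3,5-bis(benzyloxy)phenoxy]-1-phenyl-3-(trityloxy)propan-2-ol | c1ccccc1COc1cc(OCc2ccccc2)cc(c1)O[C@H](c1ccccc1)[C@H](O)COC(c1ccccc1)(c1ccccc1)c1ccccc1 | intermediate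
10 | (2R,3R)-2-(benzyloxy)-3-[3,5-bis(benzyloxy)phenoxy]-3-phenylpropyl trityl ether | c1ccccc1COc1cc(OCc2ccccc2)cc(c1)O[C@H](c1ccccc1)[C@H](OCc1ccccc1)COC(c1ccccc1)(c1ccccc1)c1ccccc1 | intermediate
11 | (2R,3R)-2-(benzyloxy)-3-[3,5-bis(benzyloxy)phenoxy]-3-phenylpropan-1-ol | c1ccccc1COc1cc(OCc2ccccc2)cc(c1)O[C@H](c1ccccc1)[C@H](OCc1ccccc1)CO | intermediate
12 | (2S,3R)-2-(benzyloxy)-3-[3,5-bis(benzyloxy)phenoxy]-3-phenylpropanal | c1ccccc1COc1cc(OCc2ccccc2)cc(c1)O[C@H](c1ccccc1)[C@H](OCc1ccccc1)C=O | intermediate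
13 | 3,5-bis(benzyloxy)-2-bromophenol | Oc1cc(OCc2ccccc2)cc(OCc2ccccc2)c1Br | intermediate
14 | (R)-4-[(R)-[3,5-bis(benzyloxy)-2-bromophenoxy](phenyl)methyl]-2,2-dimethyl-1,3-dioxolane | Brc1c(OCc2ccccc2)cc(OCc2ccccc2)cc1O[C@H](c1ccccc1)[C@H]1COC(C)(C)O1 | intermediate
15 | (2R,3R)-3-[3,5-bis(benzyloxy)-2-bromophenoxy]-3-phenylpropane-1,2-diol | Brc1c(OCc2ccccc2)cc(OCc2ccccc2)cc1O[C@H](c1ccccc1)[C@H](O)CO | intermediate
16 | (2R,3R)-3-[3,5-bis(benzyloxy)-2-bromophenoxy]-3-phenylpropane-1,2-diol bis(tert-butyldimethylsilyl) ether | Brc1c(OCc2ccccc2)cc(OCc2ccccc2)cc1O[C@H](c1ccccc1)[C@H](O[Si](C)(C)C(C)(C)C)CO[Si](C)(C)C(C)(C)C | intermediate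
17 | aryllithium from 16 (lithium on the future C8'; formed in the flask in step 14) | [Li]c1c(OCc2ccccc2)cc(OCc2ccccc2)cc1O[C@H](c1ccccc1)[C@H](O[Si](C)(C)C(C)(C)C)CO[Si](C)(C)C(C)(C)C | intermediate
18 | open-chain C4 carbinol (both epimers) with C3 benzyl ether and bis-silylated C3'–C4' diol (formed in the flask in step 14) | c1ccccc1COc1cc(OCc2ccccc2)cc(c1)O[C@H](c1ccccc1)[C@H](OCc1ccccc1)C(O)c1c(OCc2ccccc2)cc(OCc2ccccc2)cc1O[C@H](c1ccccc1)[C@H](O[Si](C)(C)C(C)(C)C)CO[Si](C)(C)C(C)(C)C | intermediate
19 | open-chain triol: C4 carbinol (both epimers), C3 benzyl ether, free (2'R,3'R) C3'–C4' diol | c1ccccc1COc1cc(OCc2ccccc2)cc(c1)O[C@H](c1ccccc1)[C@H](OCc1ccccc1)C(O)c1c(OCc2ccccc2)cc(OCc2ccccc2)cc1O[C@H](c1ccccc1)[C@H](O)CO | intermediate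
20 | C4'-O-tosylate of 19 (formed in the flask in step 15) | c1ccccc1COc1cc(OCc2ccccc2)cc(c1)O[C@H](c1ccccc1)[C@H](OCc1ccccc1)C(O)c1c(OCc2ccccc2)cc(OCc2ccccc2)cc1O[C@H](c1ccccc1)[C@H](O)COS(=O)(=O)c1ccc(C)cc1 | intermediate
21 | key-step precursor: (2R,3R)-2-(benzyloxy)-3-[3,5-bis(benzyloxy)phenoxy]-1-{2,4-bis(benzyloxy)-6-[(R)-[(R)-oxiran-2-yl](phenyl)methoxy]phenyl}-3-phenylpropan-1-ol (both C1 epimers; C1 is flavan C4) | c1ccccc1COc1cc(OCc2ccccc2)cc(c1)O[C@H](c1ccccc1)[C@H](OCc1ccccc1)C(O)c1c(OCc2ccccc2)cc(OCc2ccccc2)cc1O[C@H](c1ccccc1)[C@H]1CO1 | intermediate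
22 | ring-C-closed epoxide: 2,3-cis-3,4-trans-3,5,7-tris(benzyloxy)-4-{2,4-bis(benzyloxy)-6-[(R)-[(R)-oxiran-2-yl](phenyl)methoxy]phenyl}-2-phenylchromane (formed in the flask in step 16) | c1ccccc1COc1cc(OCc3ccccc3)c2c(c1)O[C@H](c1ccccc1)[C@H](OCc1ccccc1)[C@H]2c1c(OCc3ccccc3)cc(OCc3ccccc3)cc1O[C@H](c1ccccc1)[C@H]1CO1 | intermediate
23 | (2R,3R,4R)-3,5,7-tris(benzyloxy)-4-[(2R,3R)-5,7-bis(benzyloxy)-3-hydroxy-2-phenylchroman-8-yl]-2-phenylchromane | c1ccccc1COc1cc(OCc3ccccc3)c2c(c1)O[C@H](c1ccccc1)[C@H](OCc1ccccc1)[C@H]2c1c(OCc3ccccc3)cc(OCc3ccccc3)c2c1O[C@H](c1ccccc1)[C@H](O)C2 | intermediate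
24 | (2R,3R,4R)-4-[(2R,3R)-3,5,7-trihydroxy-2-phenylchroman-8-yl]-2-phenylchromane-3,5,7-triol | Oc1cc(O)c2c(c1)O[C@H](c1ccccc1)[C@H](O)[C@H]2c1c(O)cc(O)c2c1O[C@H](c1ccccc1)[C@H](O)C2 | target

Total step count: 17
Longest linear sequence: 13 steps (steps 1–9, then 14–17)

Steps most likely to fail

1. Step 16 (key step). The epoxide may be consumed by the medium or by the water released (solvolysis, hydride shift to an aldehyde, intermolecular arylation) before ring F has closed. Facial control in the closure of ring C may also be incomplete, and loss of H3 from the cation could scramble C3. The fallback separates the two ring closures so that each runs under its own established conditions. It sets out from 18, which is isolated when step 14 is quenched with aq NH4Cl before any fluoride is added. Camphorsulfonic acid (cat.) in CH2Cl2 at −40 °C should ionise C4 alone and close ring C while the silyl ethers survive, giving the ring-C-closed bis(silyl ether) F1. Bu4NF then frees the ring-C-closed diol F2. TsCl/Et3N/Bu2SnO (cat.) gives the ring-C-closed primary tosylate F3, which K2CO3 in MeOH closes to 22, now an isolated compound. A separate epoxy–arene cyclisation of 22 (AuCl3/AgOTf in CH2Cl2, or Sc(OTf)3 in HFIP) comes back to the route at 23.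

2. Step 14. The hindered, basic aryllithium may take a proton from the α-benzyloxy aldehyde instead of adding, leading to enolisation with loss of the β-aryloxide or to epimerisation at C3. The fallback is an acyl-substitution and reduction sequence that never has a free aldehyde. It sets out from 11. TEMPO/PhI(OAc)2 in MeCN/H2O gives (2S,3R)-2-(benzyloxy)-3-[3,5-bis(benzyloxy)phenoxy]-3-phenylpropanoic acid F4. EDC·HCl with MeNH(OMe)·HCl and iPr2NEt gives its N-methoxy-N-methylamide F5. Aryllithium 17 adds to F5 at −78 °C and gives, through the chelated tetrahedral adduct, the aryl ketone F6. NaBH4 (THF/MeOH, 0 °C) reduces F6 to 18, where the route is rejoined (fluoride then gives 19); either C4 epimer serves.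

3. Step 11. Attack of the hindered ortho-bromophenoxide on the alkoxyphosphonium ion of a carbinol flanked by the dioxolane may be slow, which leaves room for alkylation of the hydrazide or for ionisation with partial loss of inversion. The fallback is sulfonate activation followed by SN2 etherification in two separate operations. It sets out from 5. MsCl/Et3N (CH2Cl2, −20 °C) gives, with retention, (S)-[(R)-2,2-dimethyl-1,3-dioxolan-4-yl](phenyl)methyl methanesulfonate F7. The caesium phenoxide of 13 (Cs2CO3, DMF, rt) displaces the sulfonate with inversion, rejoining the route at 14.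

Further compounds
F1 | step 16 | ring-C-closed bis(silyl ether): 2,3-cis-3,4-trans-3,5,7-tris(benzyloxy)-4-{2,4-bis(benzyloxy)-6-[(1R,2R)-2,3-bis(tert-butyldimethylsilyloxy)-1-phenylpropoxy]phenyl}-2-phenylchromane | c1ccccc1COc1cc(OCc3ccccc3)c2c(c1)O[C@H](c1ccccc1)[C@H](OCc1ccccc1)[C@H]2c1c(OCc3ccccc3)cc(OCc3ccccc3)cc1O[C@H](c1ccccc1)[C@H](O[Si](C)(C)C(C)(C)C)CO[Si](C)(C)C(C)(C)C
F2 | step 16 | ring-C-closed diol: 2,3-cis-3,4-trans-3,5,7-tris(benzyloxy)-4-{2,4-bis(benzyloxy)-6-[(1R,2R)-2,3-dihydroxy-1-phenylpropoxy]phenyl}-2-phenylchromane | c1ccccc1COc1cc(OCc3ccccc3)c2c(c1)O[C@H](c1ccccc1)[C@H](OCc1ccccc1)[C@H]2c1c(OCc3ccccc3)cc(OCc3ccccc3)cc1O[C@H](c1ccccc1)[C@H](O)CO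
F3 | step 16 | ring-C-closed primary tosylate (C4'-O-tosylate of F2) | c1ccccc1COc1cc(OCc3ccccc3)c2c(c1)O[C@H](c1ccccc1)[C@H](OCc1ccccc1)[C@H]2c1c(OCc3ccccc3)cc(OCc3ccccc3)cc1O[C@H](c1ccccc1)[C@H](O)COS(=O)(=O)c1ccc(C)cc1
F4 | step 14 | (2S,3R)-2-(benzyloxy)-3-[3,5-bis(benzyloxy)phenoxy]-3-phenylpropanoic acid | c1ccccc1COc1cc(OCc2ccccc2)cc(c1)O[C@H](c1ccccc1)[C@H](OCc1ccccc1)C(=O)O
F5 | step 14 | (2S,3R)-2-(benzyloxy)-3-[3,5-bis(benzyloxy)phenoxy]-N-methoxy-N-methyl-3-phenylpropanamide | c1ccccc1COc1cc(OCc2ccccc2)cc(c1)O[C@H](c1ccccc1)[C@H](OCc1ccccc1)C(=O)N(C)OC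
F6 | step 14 | aryl ketone (C4 carbonyl) with C3 benzyl ether and bis-silylated C3'–C4' diol | c1ccccc1COc1cc(OCc2ccccc2)cc(c1)O[C@H](c1ccccc1)[C@H](OCc1ccccc1)C(=O)c1c(OCc2ccccc2)cc(OCc2ccccc2)cc1O[C@H](c1ccccc1)[C@H](O[Si](C)(C)C(C)(C)C)CO[Si](C)(C)C(C)(C)C
F7 | step 11 | (S)-[(R)-2,2-dimethyl-1,3-dioxolan-4-yl](phenyl)methyl methanesulfonate | CS(=O)(=O)O[C@@H](c1ccccc1)[C@H]1COC(C)(C)O1
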